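**Strategy.** Everything rests on disconnecting C1–C10 (eudesmane numbering), so that ring A (C1–C2–C3–C4–C5–C10) is the last ring closed. An iron-hydride hydrogen-atom-transfer reductive cyclisation joins a C9=C10 alkene and a C1 aldehyde. In one operation it should create the quaternary C10 with its methyl, the C1 carbinol and the target. The precursor is a 1,10-seco-eudesmane that already holds ring B and the complete orthocinnamate cage on O4, O6 and O15. The step exploits the all-chair array around C5: the 1,3-dioxane ring (O6–C6–C5–C4–O4) is trans-fused to ring B and holds C3 equatorial on C4, so the C10 radical reaches C1 only through the chair leading to the trans-decalin.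

Key step: step 11

Remark: locants C1–C15 follow the eudesmane numbering of the target throughout (ring A = C1–C2–C3–C4–C5–C10, ring B = C5–C6–C7–C8–C9–C10; C7 carries isopropyl, C15 is the OCH2 carbon).

Step 1
Reactants: 1 (−)-menthone
Product: 3 (S)-piperitone, via silyl enol ether 2 (not isolated)
Conditions: LiN(iPr)2, THF, −78 °C; Me3SiCl; solvent exchange; Pd(OAc)2, MeCN, 25 °C
Reagents that add atoms: none
Why: LiN(iPr)2 removes a proton kinetically from the unhindered methylene next to the carbonyl (future C5), not the C7–H that carries isopropyl, and Saegusa–Ito oxidation of 2 by Pd(OAc)2 places the double bond between C5 and C10, so the C7 stereocentre of menthone is carried into 3 untouched.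

Step 2
Reactants: 3 (S)-piperitone
Product: 4 linear trimethylsilyl dienol ether
Conditions: Me3SiOTf, Et3N, CH2Cl2, 0 °C
Reagents that add atoms: trimethylsilyl triflate, C[Si](C)(C)OS(=O)(=O)C(F)(F)F
Why: Soft enolisation (O-silylation, then deprotonation by Et3N) of a β,β-disubstituted enone should remove a γ-proton at C9 in preference to the hindered tertiary α'-proton at C7, giving the linear endocyclic dienol ether without touching the stereocentre.

Step 3
Reactants: 5 (3-bromopropoxy)(tert-butyl)dimethylsilane; 6 dimethyl oxalate
Product: 8 methyl 5-[(tert-butyldimethylsilyl)oxy]-2-oxopentanoate, via Grignard reagent 7 (not isolated)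
Conditions: Mg, THF, 40 °C; then inverse addition to 6 (excess), THF/Et2O, −78 °C
Reagents that add atoms: none
Why: Grignard acylation of an oxalate diester stops at the α-keto ester because the tetrahedral magnesium alkoxide survives at low temperature until work-up.

Step 4
Reactants: 4 linear trimethylsilyl dienol ether; 8 methyl 5-[(tert-butyldimethylsilyl)oxy]-2-oxopentanoate
Product: 10 aldol adduct (C5–C4 bond), via lithium dienolate 9 (not isolated)
Conditions: MeLi, THF, 0 °C; then 8, −78 °C; AcOH, −78 °C
Reagents that add atoms: none
Why: MeLi cleaves the O–Si bond to give the lithium dienolate regiospecifically, which adds through its α-carbon (C5) to the activated ketone of 8 in a directed aldol reaction; attack anti to the pseudoaxial C7 isopropyl group (A(1,2) strain) sets C5, and a chelated Zimmerman–Traxler chair (ring-enforced E-enolate, ester axial and bound to lithium, side chain equatorial) sets C4.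

Step 5
Reactants: 10 aldol adduct
Product: 11 anti diol ester
Conditions: Me4NBH(OAc)3, MeCN/AcOH, −30 °C
Reagents that add atoms: none
Why: Evans–Saksena reduction: the tertiary C4 hydroxyl exchanges onto boron and delivers hydride intramolecularly to the C6 ketone from the face that carries the C5–C4 bond, which should give the C6 alcohol trans to C4 and cis to isopropyl while ester, silyl ether and alkene stay inert.

Step 6
Reactants: 11 anti diol ester
Product: 12 triol
Conditions: LiBH4, THF, MeOH (1 equiv), 0 °C to 25 °C
Reagents that add atoms: none
Why: LiBH4 reduces the α-hydroxy methyl ester to the primary C15 alcohol (ester reduction) and leaves the silyl ether and the trisubstituted alkene untouched.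

Step 7
Reactants: 13 (E)-cinnamonitrile
Product: 15 trimethyl (E)-orthocinnamate, via imidate hydrochloride 14 (not isolated)
Conditions: HCl (g), MeOH (1.1 equiv), Et2O, 0 °C; evaporation; MeOH (excess), hexane, 25 °C
Reagents that add atoms: methanol, CO
Why: Pinner reaction: HCl-promoted addition of methanol to the nitrile gives the imidate salt, whose alcoholysis delivers the ortho ester and precipitates NH4Cl, the β-phenyl group disfavouring conjugate addition so that the E alkene is kept.

Step 8
Reactants: 12 triol; 15 trimethyl (E)-orthocinnamate
Product: 16 cage orthoester silyl ether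
Conditions: PPTS (cat.), CH2Cl2, 4 Å MS, 25 °C; Et3N quench
Reagents that add atoms: none
Why: Acid-catalysed transorthoesterification: the C15 and C4 hydroxyls form the dioxolane, the C6 hydroxyl then closes the dioxane, and removal of methanol drives the equilibrium to the 2,7,8-trioxabicyclo[3.2.1]octane cage, whose orthoester-carbon configuration is dictated by the three fixed carbinol carbons.

Step 9
Reactants: 16 cage orthoester silyl ether
Product: 17 cage orthoester alcohol
Conditions: TBAF, THF, 0 °C to 25 °C
Reagents that add atoms: none
Why: Fluoride-mediated desilylation is basic, so the acid-labile orthoester, the styryl group and the ring alkene should survive.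

Step 10
Reactants: 17 cage orthoester alcohol
Product: 18 cage orthoester aldehyde
Conditions: Dess–Martin periodinane, NaHCO3, CH2Cl2, 0 °C to 25 °C
Reagents that add atoms: none
Why: Buffered Dess–Martin oxidation converts the primary alcohol into the aldehyde under non-acidic conditions and does not touch the orthoester or either alkene.

Step 11
Reactants: 18 cage orthoester aldehyde
Product: 19 target CNP0190302.1
Conditions: Fe(acac)3 (0.3 equiv), PhSiH3, EtOH, 60 °C, degassed
Reagents that add atoms: none
Why: The iron hydride formed from Fe(acac)3 and PhSiH3 transfers a hydrogen atom to C9 of the trisubstituted alkene (Markovnikov) and the tertiary C10 radical adds to the C1 formyl carbon; the alkoxy radical is reduced and protonated by the medium, which makes the reversible addition productive. The closest known reaction type is the iron-hydride HAT-initiated reductive radical cyclisation of alkene-tethered ketones and aldehydes, a relative of the classical 6-exo radical addition to aldehydes. Ring A closes in the 6-exo-trig mode onto the carbonyl group. C10 is controlled by the cage: the dioxane ring trans-fused to ring B fixes C3 equatorial on C4, so only the chair transition state with the new C10–C1 bond equatorial on ring B and the methyl axial (anti to H5) is strain-free, the cis-decalin needing a twist-boat. C1 is controlled by the reversibility of the addition, which should favour the equatorial alkoxy radical (OH cis to the C10 methyl). The step needs hydrogen-atom transfer to the ring alkene in preference to the styryl group; the substrate secures this because the 1,2-disubstituted styryl alkene is flanked by the fully substituted orthoester carbon and gives no tertiary radical, and the orthoester tolerates the non-acidic medium.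

**Compound list**

1 | (−)-menthone, (2S,5R)-5-methyl-2-(propan-2-yl)cyclohexan-1-one | CC(C)[C@@H]1CC[C@@H](C)CC1=O | starting material
2 | trimethyl{[(3R,6S)-3-methyl-6-(propan-2-yl)cyclohex-1-en-1-yl]oxy}silane | CC(C)[C@@H]1CC[C@@H](C)C=C1O[Si](C)(C)C | intermediate
3 | (S)-piperitone, (6S)-3-methyl-6-(propan-2-yl)cyclohex-2-en-1-one | CC(C)[C@@H]1CCC(C)=CC1=O | intermediate
4 | trimethyl{[(6S)-3-methyl-6-(propan-2-yl)cyclohexa-1,3-dien-1-yl]oxy}silane | CC(C)[C@@H]1CC=C(C)C=C1O[Si](C)(C)C | intermediate
5 | (3-bromopropoxy)(tert-butyl)dimethylsilane | BrCCCO[Si](C)(C)C(C)(C)C | starting material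
6 | dimethyl oxalate | COC(=O)C(=O)OC | starting material
7 | {3-[(tert-butyldimethylsilyl)oxy]propyl}magnesium bromide | Br[Mg]CCCO[Si](C)(C)C(C)(C)C | intermediate
8 | methyl 5-[(tert-butyldimethylsilyl)oxy]-2-oxopentanoate | COC(=O)C(=O)CCCO[Si](C)(C)C(C)(C)C | intermediate
9 | lithium (6S)-3-methyl-6-(propan-2-yl)cyclohexa-1,3-dien-1-olate | CC(C)[C@@H]1CC=C(C)C=C1O[Li] | intermediate
10 | methyl (2S)-5-[(tert-butyldimethylsilyl)oxy]-2-hydroxy-2-[(1S,5S)-2-methyl-6-oxo-5-(propan-2-yl)cyclohex-2-en-1-yl]pentanoate (C4-unit trans to isopropyl) | CC(C)[C@@H]1CC=C(C)[C@H](C1=O)[C@](O)(C(=O)OC)CCCO[Si](C)(C)C(C)(C)C | intermediate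
11 | methyl (2S)-5-[(tert-butyldimethylsilyl)oxy]-2-hydroxy-2-[(1R,5S,6R)-6-hydroxy-2-methyl-5-(propan-2-yl)cyclohex-2-en-1-yl]pentanoate (ring-carbon descriptor change from 10 reflects CIP priority only) | CC(C)[C@@H]1CC=C(C)[C@H]([C@@H]1O)[C@](O)(C(=O)OC)CCCO[Si](C)(C)C(C)(C)C | intermediate
12 | (2S)-5-[(tert-butyldimethylsilyl)oxy]-2-[(1R,5S,6R)-6-hydroxy-2-methyl-5-(propan-2-yl)cyclohex-2-en-1-yl]pentane-1,2-diol | CC(C)[C@@H]1CC=C(C)[C@H]([C@@H]1O)[C@](O)(CO)CCCO[Si](C)(C)C(C)(C)C | intermediate
13 | (E)-cinnamonitrile | N#C/C=C/c1ccccc1 | starting material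
14 | methyl (E)-cinnamimidate hydrochloride | COC(=[NH2+])/C=C/c1ccccc1.[Cl-] | intermediate
15 | trimethyl (E)-orthocinnamate, [(E)-3,3,3-trimethoxyprop-1-en-1-yl]benzene | COC(OC)(OC)/C=C/c1ccccc1 | intermediate
16 | (4S,5R,6R,7S)-1-[(tert-butyldimethylsilyl)oxy]-1,10-seco-eudesm-9-ene-4,6,15-triol 4,6,15-[(E)-orthocinnamate] (orthoester carbon S) | CC(C)[C@@H]1CC=C(C)[C@@H]3[C@@H]1O[C@]1(/C=C/c4ccccc4)OC[C@@]3(CCCO[Si](C)(C)C(C)(C)C)O1 | intermediate
17 | (4S,5R,6R,7S)-1,10-seco-eudesm-9-ene-1,4,6,15-tetraol 4,6,15-[(E)-orthocinnamate] | CC(C)[C@@H]1CC=C(C)[C@@H]3[C@@H]1O[C@]1(/C=C/c4ccccc4)OC[C@@]3(CCCO)O1 | intermediate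
18 | (4S,5R,6R,7S)-4,6,15-trihydroxy-1,10-seco-eudesm-9-en-1-al 4,6,15-[(E)-orthocinnamate] | CC(C)[C@@H]1CC=C(C)[C@@H]3[C@@H]1O[C@]1(/C=C/c4ccccc4)OC[C@@]3(CCC=O)O1 | intermediate
19 | CNP0190302.1, (1S,4S,5R,6R,7S,10S)-eudesmane-1,4,6,15-tetraol 4,6,15-[(E)-orthocinnamate] (orthoester carbon S) | CC(C)[C@@H]1CC[C@@]2(C)[C@@H]3[C@@H]1O[C@]1(/C=C/c4ccccc4)OC[C@@]3(CC[C@@H]2O)O1 | target

**Step count.** Total: 11 steps. Longest linear sequence: 9 steps (1, 2, 4, 5, 6, 8, 9, 10, 11).

**Steps most likely to fail**

Step 11. The C10 radical may add to both faces of the formyl group and give a mixture at C1, and some hydrogen-atom transfer may go to the styryl alkene. The fallback sets out from 18 and comes back at 19, and moves the control of C1 from the radical addition to a hydride reduction. The cyclisation is run as above without regard to C1. The crude carbinols are oxidised with Dess–Martin periodinane and NaHCO3 in CH2Cl2 to the C1 ketone, (4S,5R,6R,7S,10S)-4,6,15-trihydroxyeudesman-1-one 4,6,15-[(E)-orthocinnamate] F1. NaBH4 in MeOH at 0 °C should then deliver hydride axially, from the face opposite the axial C10 methyl, to give the equatorial alcohol 19.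

Step 4. The basic lithium dienolate may be quenched by proton transfer from the enolisable keto ester 8, may react through its γ-carbon, or may show eroded facial control at C4. The fallback sets out from 4 and comes back at 10, and generates the dienolate reductively instead. NBS in THF at 0 °C brominates the dienol ether at its γ-carbon (C9) to give the γ-bromo enone (6S)-4-bromo-3-methyl-6-(propan-2-yl)cyclohex-2-en-1-one F2, as a mixture of epimers at the bromine-bearing carbon. A vinylogous Reformatsky reaction (Zn dust, THF, low temperature, 8 present) forms the much less basic zinc dienolate, which should add through C5 in a chelated chair to give 10.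

Step 8. Repeated ionisation of the allyl-stabilised dialkoxycarbenium ion may stop at monocyclic or mixed orthoesters or cleave the silyl ether, and cage closure may stall because it forces the isopropyl group axial. The fallback sets out from 12 and comes back at 16, and closes the cage oxidatively. Cinnamaldehyde dimethyl acetal with PPTS converts the C4/C15 diol into the cinnamylidene acetal of 12 F3 (a 2-styryl-1,3-dioxolane, C6–OH free, acetal-carbon epimers). DDQ in CH2Cl2 with 4 Å MS abstracts the acetal hydride, and the dioxolanylium ion is trapped by the C6 hydroxyl to give 16; this oxidative orthoester formation is known for arylidene acetals.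

**Further compounds**

F1 | step 11 | (4S,5R,6R,7S,10S)-4,6,15-trihydroxyeudesman-1-one 4,6,15-[(E)-orthocinnamate] | CC(C)[C@@H]1CC[C@@]2(C)[C@@H]3[C@@H]1O[C@]1(/C=C/c4ccccc4)OC[C@@]3(CCC2=O)O1
F2 | step 4 | (6S)-4-bromo-3-methyl-6-(propan-2-yl)cyclohex-2-en-1-one (epimers at C4 of the ring) | CC(C)[C@@H]1CC(Br)C(C)=CC1=O
F3 | step 8 | cinnamylidene acetal of the C4/C15 diol of 12 (acetal-carbon epimers) | CC(C)[C@@H]1CC=C(C)[C@H]([C@@H]1O)[C@@]1(CCCO[Si](C)(C)C(C)(C)C)COC(/C=C/c2ccccc2)O1
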